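## Retrosynthetic overview

Numbering: each half is numbered as a quinolizidin-2-one (N5, C4, C3-Me, C2=O, C1, C9a, C9, C8–C6), with primes for the second half.

1. Target ⇒ macrocyclic bis(β-amino ethyl ketone) 15. Both piperidines close by N-alkylation (N–C6), then both piperidinones by a double Mannich reaction with CH2O (N–C4–C3).
2. 15 ⇒ open-chain dimer 14. The 16-membered ring is closed by addition of a primary alkyl radical to an α-methylene ketone (bond to the CH2 on C1).
3. 14 ⇒ iodide 11 + enone 9, joined by an intermolecular radical conjugate addition. The enone of 11 is masked as its PhS adduct.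
4. 8 and 9 ⇒ (R)-sulfinimine 5 + ethyl vinyl ketone. This sets C9a = R in both halves; C9 is made racemic and the two epimers are separated, one per half (target: 9R and 9'S).
5. 5 ⇒ 5-chloropentanenitrile + 1,4-dibromobutane. Ring order: 16-membered carbocycle, then two piperidines, then two piperidinones.

Assumption: C1/C1' and C3/C3' (α to the ketones) of the target are the thermodynamically favoured configurations for the fixed C9/C9a pairs, so they are set by equilibration in the last step.

## Route

Step 1
Reactants: 1 5-chloropentanenitrile; 2 1,4-dibromobutane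
Product: 3 rac-6-bromo-2-(3-chloropropyl)hexanenitrile
Conditions: LiN(iPr)2 (LDA, 1.05 equiv), THF, −78 °C; cannulate into 2 (4 equiv), DMPU, THF, −78 → −40 °C
Reagents that add atoms: none
Why: Alkylation of a lithiated nitrile (SN2): at −78 °C the anion's own 4-exo closure onto the C–Cl end is slow, and excess dibromide ensures only one C–Br reacts; the new stereocenter (later C9) is left racemic on purpose, because the two halves of the target need opposite configurations there.

Step 2
Reactants: 3 rac-6-bromo-2-(3-chloropropyl)hexanenitrile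
Product: 4 rac-6-bromo-2-(3-chloropropyl)hexanal
Conditions: iBu2AlH (DIBAL-H, 1.2 equiv), CH2Cl2, −78 °C; then 1 M aq. HCl, 0 °C
Reagents that add atoms: water, O
Why: Partial reduction of a nitrile with DIBAL-H to the N-aluminio aldimine, then hydrolysis to the aldehyde; the alkyl halides are inert at −78 °C and no stereocenter is formed.

Step 3
Reactants: 4 rac-6-bromo-2-(3-chloropropyl)hexanal
Product: 5 (R,E)-N-[6-bromo-2-(3-chloropropyl)hexylidene]-2-methylpropane-2-sulfinamide (1:1 C2 epimers)
Conditions: (R)-tBuS(O)NH2 (1.05 equiv), CuSO4 (2 equiv), CH2Cl2, 23 °C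
Reagents that add atoms: (R)-2-methylpropane-2-sulfinamide, CC(C)(C)[S@@](=O)N
Why: Ellman condensation of an aldehyde with tert-butanesulfinamide gives the E-sulfinimine without touching the halides; the sulfur stereocenter comes from the reagent and C2 stays a 1:1 mixture.

Step 4
Reactants: 5 sulfinimine; 6 pent-1-en-3-one (ethyl vinyl ketone)
Product: 8 (5R,6R)-enone sulfinamide and 9 (5R,6S)-enone sulfinamide, via iodomethyl Mannich adduct 7 (not isolated)
Conditions: Et2AlI (1.3 equiv), 6 (1.3 equiv), CH2Cl2, −78 °C; add 5, −78 → −20 °C; then Et3N (3 equiv), 0 → 23 °C; aq. NaHCO3; separation of 8 and 9 on SiO2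
Reagents that add atoms: none
Why: Iodoalane-mediated surrogate of the aza-Morita–Baylis–Hillman reaction (conjugate addition of iodide from Et2AlI to the vinyl ketone, Mannich addition of the aluminium enolate to the sulfinimine, then E1cB loss of HI with Et3N); the enolate is delivered through a closed, sulfinyl-oxygen-chelated transition state, so the (R)-sulfinyl group sets C5 (later C9a) as R in both C6 epimers, which are separated as 8 (later the 9R half) and 9 (later the 9'S half); amine or phosphine catalysts are avoided because of the alkyl bromide.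

Step 5
Reactants: 8 (5R,6R)-enone sulfinamide
Product: 11 (5R,6R)-sulfide iodide, via sulfide bromide 10 (not isolated)
Conditions: PhSH (1.0 equiv), Et3N (0.1 equiv), acetone, 0 °C, 30 min; then NaI (5 equiv), 23 °C, 2 h
Reagents that add atoms: benzenethiol, Sc1ccccc1; sodium iodide, [Na+].[I-]
Why: Thia-Michael addition switches off the enone of the future radical donor (its own radical would otherwise close an 8-membered ring onto it), and Finkelstein exchange turns only the primary bromide into the iodide, which silyl radicals abstract about two hundred times faster than the bromide of partner 9; the new sulfide-bearing center is unselective and is erased in step 7.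

Step 6
Reactants: 11 (5R,6R)-sulfide iodide; 9 (5R,6S)-enone sulfinamide (1.3 equiv)
Product: 12 masked open-chain dimer
Conditions: (Me3Si)3SiH (1.2 equiv, added over 4 h), V-70 [2,2'-azobis(4-methoxy-2,4-dimethylvaleronitrile), 0.2 equiv], degassed PhCF3, 30 °C, 0.2 M
Reagents that add atoms: none
Why: Giese reaction (intermolecular radical conjugate addition): the silyl radical takes iodine from 11 selectively, the primary radical adds to the CH2 terminus of the α-methylene ketone of 9 and the α-keto radical takes H from the silane; 30 °C keeps the 1,5-hydrogen shift slow; the new center α to the ketone forms as a mixture and is equilibrated in step 9.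

Step 7
Reactants: 12 masked open-chain dimer
Product: 14 open-chain dimer enone, via beta-sulfinyl ketone 13 (not isolated)
Conditions: NaIO4 (1.1 equiv), MeOH–H2O 4:1, 0 °C; extract; then toluene, 60 °C, 2 h
Reagents that add atoms: none
Why: Chemoselective periodate oxidation of the aryl sulfide to the sulfoxide (sulfinamides and alkyl halides are expected to survive at 0 °C), then thermal syn-elimination of benzenesulfenic acid from the β-sulfinyl ketone regenerates the α-methylene ketone; no stereocenter of the final product is affected.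

Step 8
Reactants: 14 open-chain dimer enone
Product: 15 macrocyclic bis-sulfinamide diketone
Conditions: (Me3Si)3SiH (1.5 equiv) and V-70 (0.3 equiv) in PhCF3, syringe pump over 12 h into 14 (2 mM, degassed PhCF3), 30 °C
Reagents that add atoms: none
Why: Radical macrocyclization by Giese addition (Porter-type): at 2 mM the primary radical from the C–Br end has the α-methylene ketone of the other half as its only acceptor and closes the 16-membered ring (its own half has no acceptor left, so no 8-membered ring can form), then the α-keto radical is reduced by the silane; the new center α to the ketone is again a mixture, corrected in step 9.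

Step 9
Reactants: 15 macrocyclic bis-sulfinamide diketone; 16 formaldehyde
Product: 20 target CNP0268544.8, via diammonium dichloride 17 (not isolated), via bis-piperidine diketone 18 (not isolated), via kinetic epimer mixture 19 (not isolated)
Conditions: HCl (4 M in dioxane), MeOH, 0 °C, 1 h; evaporate; NaHCO3 (8 equiv), NaI (0.2 equiv), MeCN, 40 °C, 12 h; then 37% aq. CH2O (2.1 equiv), MeOH, 23 °C, 16 h
Reagents that add atoms: none
Why: Acid cleavage of the sulfinamides, 6-exo-tet N-alkylation to the two piperidines and a double intramolecular Mannich reaction with formaldehyde (6-endo attack of the ketone enol on the N-methylene iminium) build both quinolizidin-2-ones; C9 and C9a are not touched, while C1 and C3 equilibrate through the enols in the bicarbonate-buffered medium to the more stable arrangement (C3 methyl equatorial, C1 chain anti to the C9 chain), which is the target.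

## Compound list

1 | 5-chloropentanenitrile | N#CCCCCCl | starting material
2 | 1,4-dibromobutane | BrCCCCBr | starting material
3 | rac-6-bromo-2-(3-chloropropyl)hexanenitrile | N#CC(CCCCl)CCCCBr | intermediate
4 | rac-6-bromo-2-(3-chloropropyl)hexanal | O=CC(CCCCl)CCCCBr | intermediate
5 | (R,E)-N-[6-bromo-2-(3-chloropropyl)hexylidene]-2-methylpropane-2-sulfinamide, 1:1 mixture of C2 epimers (C2 left open in the SMILES) | CC(C)(C)[S@@](=O)/N=C/C(CCCCl)CCCCBr | intermediate
6 | pent-1-en-3-one | CCC(=O)C=C | starting material
7 | (R)-N-[(5R)-10-bromo-6-(3-chloropropyl)-4-(iodomethyl)-3-oxodecan-5-yl]-2-methylpropane-2-sulfinamide, C4 and C6 epimer mixture | CCC(=O)C(CI)[C@H](N[S@](=O)C(C)(C)C)C(CCCCl)CCCCBr | intermediate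
8 | (R)-N-[(5R,6R)-10-bromo-6-(3-chloropropyl)-4-methylidene-3-oxodecan-5-yl]-2-methylpropane-2-sulfinamide | CCC(=O)C(=C)[C@H](N[S@](=O)C(C)(C)C)[C@@H](CCCCl)CCCCBr | intermediate
9 | (R)-N-[(5R,6S)-10-bromo-6-(3-chloropropyl)-4-methylidene-3-oxodecan-5-yl]-2-methylpropane-2-sulfinamide | CCC(=O)C(=C)[C@H](N[S@](=O)C(C)(C)C)[C@H](CCCCl)CCCCBr | intermediate
10 | (R)-N-[(5R,6R)-10-bromo-6-(3-chloropropyl)-3-oxo-4-[(phenylsulfanyl)methyl]decan-5-yl]-2-methylpropane-2-sulfinamide, C4 epimers | CCC(=O)C(CSc1ccccc1)[C@H](N[S@](=O)C(C)(C)C)[C@@H](CCCCl)CCCCBr | intermediate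
11 | (R)-N-[(5R,6R)-6-(3-chloropropyl)-10-iodo-3-oxo-4-[(phenylsulfanyl)methyl]decan-5-yl]-2-methylpropane-2-sulfinamide, C4 epimers | CCC(=O)C(CSc1ccccc1)[C@H](N[S@](=O)C(C)(C)C)[C@@H](CCCCl)CCCCI | intermediate
12 | masked open-chain dimer: C10 of 11 (iodine lost) bonded to the methylidene carbon of 9; the (5R,6R) half carries PhSCH2, the (5R,6S) half carries the (CH2)4Br chain; centers α to the ketones are mixtures | CCC(=O)C(CSc1ccccc1)[C@H](N[S@](=O)C(C)(C)C)[C@@H](CCCCl)CCCCCC(C(=O)CC)[C@H](N[S@](=O)C(C)(C)C)[C@H](CCCCl)CCCCBr | intermediate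
13 | phenyl sulfoxide of 12 (β-sulfinyl ketone) | CCC(=O)C(CS(=O)c1ccccc1)[C@H](N[S@](=O)C(C)(C)C)[C@@H](CCCCl)CCCCCC(C(=O)CC)[C@H](N[S@](=O)C(C)(C)C)[C@H](CCCCl)CCCCBr | intermediate
14 | open-chain dimer enone: as 12, with the (5R,6R) half carrying the free 4-methylidene ketone | CCC(=O)C(=C)[C@H](N[S@](=O)C(C)(C)C)[C@@H](CCCCl)CCCCCC(C(=O)CC)[C@H](N[S@](=O)C(C)(C)C)[C@H](CCCCl)CCCCBr | intermediate
15 | N,N'-[(1R,2R,9R,10S)-2,10-bis(3-chloropropyl)-8,16-dipropanoylcyclohexadecane-1,9-diyl]bis[(R)-2-methylpropane-2-sulfinamide], C8/C16 epimer mixture | [C@@H]1(N[S@](=O)C(C)(C)C)[C@@H](CCCCl)CCCCCC(C(=O)CC)[C@H](N[S@](=O)C(C)(C)C)[C@H](CCCCl)CCCCCC1C(=O)CC | intermediate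
16 | formaldehyde | C=O | starting material
17 | (1R,2R,9R,10S)-2,10-bis(3-chloropropyl)-8,16-dipropanoylcyclohexadecane-1,9-diamine dihydrochloride, C8/C16 epimer mixture | [C@@H]1(N)[C@@H](CCCCl)CCCCCC(C(=O)CC)[C@H](N)[C@H](CCCCl)CCCCCC1C(=O)CC.Cl.Cl | intermediate
18 | bis-piperidine diketone: in 17 each nitrogen has displaced the chloride of the neighbouring arm; (9R,9aR) in one half, (9'S,9a'R) in the other; C1/C1' mixture | [C@@H]12NCCC[C@H]1CCCCCC(C(=O)CC)[C@@H]3NCCC[C@@H]3CCCCCC2C(=O)CC | intermediate
19 | target constitution, C9/C9a/C9'/C9a' as in the target, C1/C3/C1'/C3' as epimer mixture | CC1CN2CCC[C@H]3CCCCCC4C(=O)C(C)CN5CCC[C@H](CCCCCC(C1=O)[C@@H]32)[C@H]45 | intermediate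
20 | CNP0268544.8: macrocyclic bis(3-methylquinolizidin-2-one), (1S,3S,9R,9aR) half and (1'R,3'S,9'S,9a'R) half joined C9–(CH2)5–C1' and C9'–(CH2)5–C1 | C[C@H]1CN2CCC[C@H]3CCCCC[C@H]4C(=O)[C@@H](C)CN5CCC[C@H](CCCCC[C@H](C1=O)[C@@H]32)[C@H]45 | target

## Step count and risks

Total step count: 9. Longest linear sequence: 9 (1 → 20; compound 9 from step 4 re-enters in step 6).

The three steps most likely to fail:

Step 4. The aliphatic, α-branched sulfinimine may react sluggishly with the iodo-enolate, the diastereoselectivity at C5 may be modest, or Et2AlI may exchange the chain bromide. The fallback sets out from 4 and comes back at F6 and F7, which are carried on in place of 8 and 9. Pent-1-yn-3-one (CCC(=O)C#C, an extra starting material with six heavy atoms) is hydroaluminated with iBu2AlH/HMPA in THF at 0 °C to the 1-acylvinyl alane [1-(propanoyl)ethenyl]bis(2-methylpropyl)alumane F1 (not isolated). This preformed carbon nucleophile is added to sulfinimine F5 (made with CuSO4 from 4 and the tBuS(O)NH2 enantiomer that gives the drawn C5 configuration) at −78 → 0 °C and gives F6 and F7 directly after aqueous work-up, with no iodide and no elimination.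

Step 8. The ring closure competes with reduction of the chain radical, a 1,5-hydrogen shift from C9–H, and oligomerisation. The fallback sets out from 14 and comes back at 15. It replaces the free-radical chain by a nickel-mediated reductive conjugate addition, in which the alkyl bromide and the enone are joined at the metal. Compound 14 is added by syringe pump to NiCl2(dme)/neocuproine (10 mol %), manganese powder and Et3SiCl in DMF at 40 °C. This gives the ring-closed triethylsilyl enol ether of macrocycle 15 F2, which is cleaved with Bu4NF/AcOH in THF to 15.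

Step 9. C9a is β to the ketone, so the free β-amino ketones (17, 18 as free bases) can epimerise by retro-Michael/Michael during the basic N-alkylation; the Mannich closure may also stop at mixed C1/C3 epimers. The fallback sets out from 15 and comes back at 18. Compound 15 is treated with HC(OMe)3 and anhydrous HCl in MeOH, which removes both sulfinyl groups and ketalises both ketones to give (1R,2R,9R,10S)-2,10-bis(3-chloropropyl)-8,16-bis(1,1-dimethoxypropyl)cyclohexadecane-1,9-diamine dihydrochloride F3. K2CO3/NaI in MeCN at 60 °C then closes both piperidines to the bis(dimethyl ketal) of bis-piperidine 18 F4, which cannot undergo retro-Michael. Aqueous 1 M HCl with 37% CH2O unmasks the ketones and delivers 18 as its salt, which is buffered to pH 5 (NaOAc) and cyclises on to 20 as in step 9 without ever being a free base.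

Further compounds
F1 | step 4 | [1-(propanoyl)ethenyl]bis(2-methylpropyl)alumane | CCC(=O)C(=C)[Al](CC(C)C)CC(C)C
F2 | step 8 | triethylsilyl enol ether of macrocycle 15 (enol ether on the ring-closing half) | [C@@H]1(N[S@](=O)C(C)(C)C)[C@@H](CCCCl)CCCCCC(C(=O)CC)[C@H](N[S@](=O)C(C)(C)C)[C@H](CCCCl)CCCCCC1=C(O[Si](CC)(CC)CC)CC
F3 | step 9 | (1R,2R,9R,10S)-2,10-bis(3-chloropropyl)-8,16-bis(1,1-dimethoxypropyl)cyclohexadecane-1,9-diamine dihydrochloride | [C@@H]1(N)[C@@H](CCCCl)CCCCCC(C(OC)(OC)CC)[C@H](N)[C@H](CCCCl)CCCCCC1C(OC)(OC)CC.Cl.Cl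
F4 | step 9 | bis(dimethyl ketal) of bis-piperidine 18 | [C@@H]12NCCC[C@H]1CCCCCC(C(OC)(OC)CC)[C@@H]3NCCC[C@@H]3CCCCCC2C(OC)(OC)CC
F5 | step 4 | (E)-N-[6-bromo-2-(3-chloropropyl)hexylidene]-2-methylpropane-2-sulfinamide, 1:1 mixture of C2 epimers (one configuration at sulfur, left unspecified in the SMILES of F5–F7) | CC(C)(C)S(=O)/N=C/C(CCCCl)CCCCBr
F6 | step 4 | N-[(5R,6R)-10-bromo-6-(3-chloropropyl)-4-methylidene-3-oxodecan-5-yl]-2-methylpropane-2-sulfinamide | CCC(=O)C(=C)[C@H](NS(=O)C(C)(C)C)[C@@H](CCCCl)CCCCBr
F7 | step 4 | N-[(5R,6S)-10-bromo-6-(3-chloropropyl)-4-methylidene-3-oxodecan-5-yl]-2-methylpropane-2-sulfinamide | CCC(=O)C(=C)[C@H](NS(=O)C(C)(C)C)[C@H](CCCCl)CCCCBr
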